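**Retrosynthetic overview**
1. The target is a (2R,3S,4S)-oxolane. C7'H2 and C9H2OH are unmasked together by reductive opening of ring B of a cis-fused 2,6-diaryl furofuran, at the latent para-hydroxybenzylic C7'–O bond.
2. The furofuran comes from an acyclic epoxy cinnamyl ether. One titanocene radical/iodine cascade forms C8–C8' (ring A) and then C7'–O (ring B) in the same flask.
3. The epoxy cinnamyl ether comes from an allyl ether and isoeugenyl benzyl ether by cross-metathesis. The allyl ether comes from an epoxy alcohol and allyl bromide.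
4. The epoxy alcohol comes from Sharpless kinetic resolution of the aryl vinyl carbinol made from 3,4,5-trimethoxybenzaldehyde and vinylmagnesium bromide. This single carbinol centre (C7) steers C8 and C8'.
5. Ring order: rings A and B form together in step 5; ring B is opened again in step 6 and ring A stays.

Assumption: the SMILES is read as the (2R,3S,4S)-oxolane (2,3-trans, 3,4-cis, antipodal to the (+)-lariciresinol series); lignan locants C7–C9 (trimethoxyphenyl half) and C7'–C9' (guaiacyl half) are used, ring A is the oxolane kept in the target, ring B is the one opened at the end, and cyclopentadienyl ligands on titanium are drawn sigma-bonded in the SMILES.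

**Step 1**
Reactants: 1 3,4,5-trimethoxybenzaldehyde; 2 vinylmagnesium bromide
Product: 4 (±)-1-(3,4,5-trimethoxyphenyl)prop-2-en-1-ol, via bromomagnesium alkoxide 3 (not isolated)
Conditions: 2 (1.2 equiv), THF, 0 °C; then aq NH4Cl
Reagents that add atoms: none
Why: Grignard 1,2-addition of the vinyl nucleophile to the aldehyde gives the aryl vinyl carbinol as a racemate, whose stereocentre is sorted out in the next step.

**Step 2**
Reactants: 4 (±)-1-(3,4,5-trimethoxyphenyl)prop-2-en-1-ol
Product: 5 (S)-[(R)-oxiran-2-yl](3,4,5-trimethoxyphenyl)methanol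
Conditions: Ti(OiPr)4 (15 mol %), L-(+)-DIPT (18 mol %), TBHP (0.5 equiv, decane), 4 Å MS, CH2Cl2, −20 °C, stopped at about 45% conversion; chromatography
Reagents that add atoms: tert-butyl hydroperoxide, CC(C)(C)OO
Why: In this Sharpless kinetic resolution (asymmetric epoxidation) with L-(+)-DIPT the (R)-carbinol, the spatial analogue of the fast-reacting (S)-alkyl vinyl carbinols, is epoxidised much faster than its antipode and gives the erythro epoxy alcohol, so the carbinol centre that becomes C2 of the oxolane is fixed here while the epoxide centre is only transient.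

**Step 3**
Reactants: 5 (S)-[(R)-oxiran-2-yl](3,4,5-trimethoxyphenyl)methanol; 6 allyl bromide
Product: 8 (R)-2-[(S)-(allyloxy)(3,4,5-trimethoxyphenyl)methyl]oxirane, via sodium alkoxide 7 (not isolated)
Conditions: NaH (1.2 equiv), 6 (1.5 equiv), Bu4NI (5 mol %), THF, 0 °C to rt
Reagents that add atoms: none
Why: Williamson ether synthesis on the sodium alkoxide with a reactive allylic halide in an aprotic medium, where Payne migration is slow, leaves both stereocentres untouched.

**Step 4**
Reactants: 8 (R)-2-[(S)-(allyloxy)(3,4,5-trimethoxyphenyl)methyl]oxirane; 9 (E)-1-(benzyloxy)-2-methoxy-4-(prop-1-en-1-yl)benzene (isoeugenyl benzyl ether)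
Product: 10 (R)-2-[(S)-{[(E)-3-(4-benzyloxy-3-methoxyphenyl)prop-2-en-1-yl]oxy}(3,4,5-trimethoxyphenyl)methyl]oxirane
Conditions: 9 (2.5 equiv), second-generation Hoveyda–Grubbs catalyst RuCl2(H2IMes)(=CH-C6H4-2-OiPr) (5 mol %), CH2Cl2, 40 °C, argon sweep
Reagents that add atoms: none
Why: Olefin cross-metathesis between the terminal allyl ether and an excess of the propenylarene expels propene and gives the conjugated E-styrenyl ether under thermodynamic control without touching the epoxide or the stereocentres.

**Step 5 (key step)**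
Reactants: 10 (R)-2-[(S)-{[(E)-3-(4-benzyloxy-3-methoxyphenyl)prop-2-en-1-yl]oxy}(3,4,5-trimethoxyphenyl)methyl]oxirane
Product: 14 (3R,3aS,6R,6aS)-3-(4-benzyloxy-3-methoxyphenyl)-6-(3,4,5-trimethoxyphenyl)-1,3,3a,4,6,6a-hexahydrofuro[3,4-c]furan, via titanoxy radical 11 (not isolated), via benzyltitanium alkoxide 12 (not isolated), via benzylic iodide 13 (not isolated)
Conditions: Cp2TiCl2 (2.5 equiv), Zn dust, THF, rt, green Cp2TiCl solution added slowly to 10; then I2 (1.5 equiv), 60 °C; recrystallisation
Reagents that add atoms: none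
Why: Nugent–RajanBabu epoxide opening by trivalent titanium gives the secondary radical 11, which closes ring A by 5-exo-trig cyclisation through a chair-like Beckwith–Houk transition state (the aryl group at C7 pseudo-equatorial and hence trans to the new C8' side chain, the C8 substituent cis to it as usual for a 1-substituted hexenyl radical); the benzylic radical is then captured as 12, iodine turns it into the readily ionised iodide 13, and the titanium alkoxide closes ring B by an SN1-like displacement that only the 3,4-cis isomer can undergo and that places the aryl group on the convex face.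

**Step 6**
Reactants: 14 (3R,3aS,6R,6aS)-3-(4-benzyloxy-3-methoxyphenyl)-6-(3,4,5-trimethoxyphenyl)-1,3,3a,4,6,6a-hexahydrofuro[3,4-c]furan
Product: 16 4-{[(3S,4S,5R)-4-(hydroxymethyl)-5-(3,4,5-trimethoxyphenyl)oxolan-3-yl]methyl}-2-methoxyphenol, via phenolic furofuran 15 (not isolated)
Conditions: H2 (1 atm), 10% Pd/C, EtOH, rt, stopped after uptake of 2 equiv H2
Reagents that add atoms: none
Why: In this catalytic hydrogenolysis the O-benzyl group goes first, and the freed para-hydroxy group (quinone-methide-like activation plus relief of bicyclic strain) should then make the benzylic C7'–O bond of ring B much more labile than the C7–O bond next to the hindered non-phenolic trimethoxyphenyl ring, as in the conversion of pinoresinol into lariciresinol, so C7' becomes CH2 and C9 is released as CH2OH while the three remaining stereocentres are untouched.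

**Compound list**
1 | 3,4,5-trimethoxybenzaldehyde | COc1cc(C=O)cc(OC)c1OC | starting material
2 | vinylmagnesium bromide | C=C[Mg]Br | starting material
3 | bromomagnesium 1-(3,4,5-trimethoxyphenyl)prop-2-en-1-olate (racemic) | C=CC(O[Mg]Br)c1cc(OC)c(OC)c(OC)c1 | intermediate
4 | (±)-1-(3,4,5-trimethoxyphenyl)prop-2-en-1-ol | C=CC(O)c1cc(OC)c(OC)c(OC)c1 | intermediate
5 | (S)-[(R)-oxiran-2-yl](3,4,5-trimethoxyphenyl)methanol | O[C@@H](c1cc(OC)c(OC)c(OC)c1)[C@H]1CO1 | intermediate
6 | allyl bromide | C=CCBr | starting material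
7 | sodium alkoxide of 5 | [Na+].[O-][C@@H](c1cc(OC)c(OC)c(OC)c1)[C@H]1CO1 | intermediate
8 | (R)-2-[(S)-(allyloxy)(3,4,5-trimethoxyphenyl)methyl]oxirane | C=CCO[C@@H](c1cc(OC)c(OC)c(OC)c1)[C@H]1CO1 | intermediate
9 | (E)-1-(benzyloxy)-2-methoxy-4-(prop-1-en-1-yl)benzene (isoeugenyl benzyl ether) | C/C=C/c1ccc(OCc2ccccc2)c(OC)c1 | starting material
10 | (R)-2-[(S)-{[(E)-3-(4-benzyloxy-3-methoxyphenyl)prop-2-en-1-yl]oxy}(3,4,5-trimethoxyphenyl)methyl]oxirane | COc1cc(/C=C/CO[C@@H](c2cc(OC)c(OC)c(OC)c2)[C@H]2CO2)ccc1OCc1ccccc1 | intermediate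
11 | open-chain C8 radical with C9–O–TiCp2Cl | COc1cc(/C=C/CO[C@@H](c2cc(OC)c(OC)c(OC)c2)[CH]CO[Ti](Cl)(C2C=CC=C2)C2C=CC=C2)ccc1OCc1ccccc1 | intermediate
12 | ring A oxolane with C7'–TiCp2Cl and C9–O–TiCp2Cl (C7' undefined) | COc1cc(ccc1OCc2ccccc2)C([Ti](Cl)(C7C=CC=C7)C8C=CC=C8)[C@@H]3CO[C@@H](c4cc(OC)c(OC)c(OC)c4)[C@@H]3CO[Ti](Cl)(C5C=CC=C5)C6C=CC=C6 | intermediate
13 | ring A oxolane with C7'–I and C9–O–TiCp2Cl (C7' undefined) | COc1cc(ccc1OCc2ccccc2)C(I)[C@@H]3CO[C@@H](c4cc(OC)c(OC)c(OC)c4)[C@@H]3CO[Ti](Cl)(C5C=CC=C5)C6C=CC=C6 | intermediate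
14 | (3R,3aS,6R,6aS)-3-(4-benzyloxy-3-methoxyphenyl)-6-(3,4,5-trimethoxyphenyl)-1,3,3a,4,6,6a-hexahydrofuro[3,4-c]furan | COc1cc(ccc1OCc2ccccc2)[C@H]3[C@@H]4CO[C@@H](c5cc(OC)c(OC)c(OC)c5)[C@@H]4CO3 | intermediate
15 | 4-[(3R,3aS,6R,6aS)-6-(3,4,5-trimethoxyphenyl)-1,3,3a,4,6,6a-hexahydrofuro[3,4-c]furan-3-yl]-2-methoxyphenol | COc1cc(ccc1O)[C@H]2[C@@H]3CO[C@@H](c4cc(OC)c(OC)c(OC)c4)[C@@H]3CO2 | intermediate
16 | 4-{[(3S,4S,5R)-4-(hydroxymethyl)-5-(3,4,5-trimethoxyphenyl)oxolan-3-yl]methyl}-2-methoxyphenol (CNP0423112.2) | COc1cc(C[C@@H]2CO[C@@H](c3cc(OC)c(OC)c(OC)c3)[C@@H]2CO)ccc1O | target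

**Total step count:** 6. **Longest linear sequence:** 6 (1 → 4 → 5 → 8 → 10 → 14 → 16).

**Three steps most likely to fail**

Step 5 (cascade). The risks are deoxygenation of 11 to an alkene, poor capture of the benzylic radical, and reduction or elimination of 13 before ring B closes. The fallback sets out from 10 and uses the same titanium radical cyclisation, but ends it reductively instead of oxidatively. Protonolysis of 12 with dilute aqueous acid gives [(2R,3S,4S)-4-(4-benzyloxy-3-methoxybenzyl)-2-(3,4,5-trimethoxyphenyl)oxolan-3-yl]methanol F1, which is separated from its 3,4-trans isomer by chromatography. A short hydrogenolysis of the O-benzyl group (H2, Pd/C, EtOAc) then brings it back to the route at 16.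

Step 6 (site selectivity of the hydrogenolysis). The preference for C7'–O over C7–O on an unsymmetrical furofuran is a prediction, and the palladium surface may also attack C7–O or over-reduce to the ring-opened diol. The fallback sets out from 14. The hydrogenolysis is stopped after 1 equiv H2 and 15 is isolated. The approach then changes from surface hydrogenolysis to ionic hydrogenation with BF3·OEt2 and Et3SiH in CH2Cl2 at −40 °C. Only the para-hydroxybenzylic C7'–O bond ionises, giving the O-protonated para-quinone methide F2. This takes hydride from the silane and comes back to the route at 16.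

Step 4 (cross-metathesis). The risks are homodimerisation of 9, isomerisation of the allyl ether and modest conversion. The fallback sets out from 5, skips 8, and replaces metathesis by a convergent SN2 etherification. Bought 4-benzyloxy-3-methoxybenzaldehyde F3 is treated with 2 to give (±)-1-(4-benzyloxy-3-methoxyphenyl)prop-2-en-1-ol F4. PBr3 in Et2O at 0 °C converts F4, with allylic transposition, into (E)-4-benzyloxy-3-methoxycinnamyl bromide F5, which is used crude. Alkylation of 5 with F5 (NaH, THF, 0 °C) comes back to the route at 10.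

**Further compounds**
F1 | step 5 | [(2R,3S,4S)-4-(4-benzyloxy-3-methoxybenzyl)-2-(3,4,5-trimethoxyphenyl)oxolan-3-yl]methanol | COc1cc(C[C@@H]2CO[C@@H](c3cc(OC)c(OC)c(OC)c3)[C@@H]2CO)ccc1OCc1ccccc1
F2 | step 6 | O-protonated para-quinone methide from ring B opening of 15 | COC1=CC(=C[C@@H]2CO[C@@H](c3cc(OC)c(OC)c(OC)c3)[C@@H]2CO)C=CC1=[OH+]
F3 | step 4 | 4-benzyloxy-3-methoxybenzaldehyde (bought) | COc1cc(C=O)ccc1OCc1ccccc1
F4 | step 4 | (±)-1-(4-benzyloxy-3-methoxyphenyl)prop-2-en-1-ol | C=CC(O)c1ccc(OCc2ccccc2)c(OC)c1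
F5 | step 4 | (E)-4-benzyloxy-3-methoxycinnamyl bromide | COc1cc(/C=C/CBr)ccc1OCc1ccccc1
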